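At 30 min the feed of J has been over for 10.0 min, and that is when I must read the flask.

| flask | J | L | remark | time |
|---|---|---|---|---|
| teal | 0.060 M (fed, over 20 min) | 0.089 M | run made earlier; the fed solution adds 0.50 times the starting volume |  |
| blue | 0.13 M (fed, over 20 min) | 0.089 M | run made earlier; the fed solution adds 0.50 times the starting volume |  |
| flask | 0.089 M (fed, over 20 min) | 0.0890 M | the fed solution adds 0.50 times the starting volume | 30 min |

| run | time / min | Z / % | Q / % | J / % | X / % |
|---|---|---|---|---|---|
| teal | 2.50 | 0 | 1.4 | 9.6 | 1.2 |
| teal | 5.00 | 1.4 | 0.3 | 17.4 | 1.7 |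
| teal | 8.00 | 5.6 | 2.1 | 22.9 | 2.3 |
| teal | 15.0 | 17.8 | 9.5 | 34.1 | 7.1 |
| teal | 30.0 | 44.2 | 20.5 | 14.4 | 10.3 |
| blue | 2.50 | 0.4 | 0 | 11.0 | 0 |
| blue | 8.00 | 3.7 | 3.6 | 24.2 | 5.2 |
| blue | 15.0 | 15.0 | 7.8 | 34.4 | 8.1 |
| blue | 20.0 | 27.0 | 16.7 | 38.7 | 11.9 |
| blue | 30.0 | 43.2 | 20.5 | 16.8 | 10.0 |

(scatter of a reading: 1 percentage point)

- percentages count the J that a species holds: one E counts as two
- X is meant together with its E
- every charge counts on the volume at the start, and the solution that is fed holds the whole dose
- what may be going on: J + X <-> E; J + L -> G; X <-> Q; X <-> Z; J <-> X; J <-> Q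
- percentages count the whole charge, also what has not yet gone in
- in an amount of X, one E counts as one X
- a reading or a percentage of J is of its free form alone

1. the largest share of what was charged as J, at 30 min belongs to (X / J / Q / Z)
2. the largest share itself, whichever of these holds it, in percent of the J charged

At that time Z leads both earlier runs, holding more than Q, J or X. So I bracket Z. The flask's charge of 0.089 M lies between the two earlier charges, so if the share moves steadily with charge, my upper bound is the teal reading of 44.2% and my lower bound the blue reading of 43.2%, each widened by the scatter of 1 percentage point.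

To tighten this, I take the change of the Z share per unit of the natural logarithm of the J charge, which is −1.3 points; I call it the charge slope. First-order steps leave it flat, and this reading rests on a difference of 1 point against that scatter. Moving from teal to the flask's charge, it gives 43.7%.

The forecast names Z at 43.7%, inside the bracket, holding that “the main paths behave as first order in J”. It stands on the same two readings, so our meeting is no check.

The flask gives Z at 44.4%.

    J + X ⇌ E, settled at all times (K = 15.9 /M)
    J + L → G (k = 0.177 /M/min)
    X ⇌ Q (k = 0.00506 /min)
    X ⇌ Z (K = 7.97, k = 0.464 /min)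
    J ⇌ X (K = 1.20, k = 0.0873 /min)
    J ⇌ Q (K = 2.20, k = 0.0345 /min)

That is 0.20 points above the teal reading, within its scatter of 1 point, and the forecast holds. In the flask, E holds 2.39% of the J charged at 30.0 min. For a neighbour flask charged with 0.36 M of J, the charge slope reckons 41.9% of Z. That neighbour holds 39.1% of Z, with 9.81% in E.

All runs were computed with constants of no real substance; noise was put on by code.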